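**Retrosynthetic overview**
1. 17 ⇐ 16: hydrogenolysis of two O‑benzyl groups, no skeletal change.
2. 16 ⇐ 3 + 10 + 11 in one flask: C3–C4 and C6'–C7' are cut together. C3 and C6' are the two ends of the C7 bis‑carbamate 3, each used as a sparteine‑bound α‑oxygenated carbanion (a carbinol carbon acting as the nucleophile) and joined to the boron‑bearing carbon of a boronic ester.
3. 10 ⇐ 6 ⇐ 4: benzylic C–B bond by lateral lithiation–borylation of O,O‑dibenzyl ethyl orsellinate.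
4. 3 ⇐ 1 + 2: double carbamoylation of heptane‑1,7‑diol.
5. Ring order: the benzene ring is bought; the lactone, the only ring made, closes in the key step once the C3 alkoxide is unmasked next to the ester.

Assumption: side‑chain carbons are numbered C1'–C11' outwards from C3; (−)‑sparteine (recovered by acid–base extraction) and boronic ester 11 are bought.

**Route**

Step 1
Reactants: 1 heptane‑1,7‑diol; 2 N,N‑diisopropylcarbamoyl chloride
Product: 3 heptane‑1,7‑diyl bis(N,N‑diisopropylcarbamate)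
Conditions: 2 (2.4 equiv), Et3N (3 equiv), DMAP (cat.), CH2Cl2, reflux, 24 h
Reagents that add atoms: N,N‑diisopropylcarbamoyl chloride (2), CC(C)N(C(C)C)C(Cl)=O
Why: O‑carbamoylation of both primary hydroxyls (acyl substitution, Et3N takes up HCl) installs the hindered carbamates that later direct and stabilise α‑lithiation; no stereocentre is formed.

Step 2
Reactants: 4 ethyl 2,4‑dihydroxy‑6‑methylbenzoate; 5 benzyl bromide
Product: 6 ethyl 2,4‑bis(benzyloxy)‑6‑methylbenzoate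
Conditions: 5 (2.5 equiv), K2CO3 (3 equiv), DMF, 70 °C, 12 h
Reagents that add atoms: benzyl bromide (5), BrCc1ccccc1
Why: Williamson ether synthesis (phenoxide SN2 on benzyl bromide), run warm in DMF so that the hydrogen‑bonded 2‑hydroxyl is alkylated as well; no stereocentre is formed.

Step 3
Reactants: 6 ethyl 2,4‑bis(benzyloxy)‑6‑methylbenzoate; 7 2‑isopropoxy‑4,4,5,5‑tetramethyl‑1,3,2‑dioxaborolane
Product: 10 ethyl 2,4‑bis(benzyloxy)‑6‑[(4,4,5,5‑tetramethyl‑1,3,2‑dioxaborolan‑2‑yl)methyl]benzoate, via benzylic lithium 8 (not isolated), via isopropoxyborate 9 (not isolated)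
Conditions: LiN(iPr)2 (1.1 equiv), THF, −78 °C, 10 min; 7 (1.5 equiv), −78 °C, 1 h; HCl (2 M in Et2O), −78 °C → rt
Reagents that add atoms: 2‑isopropoxy‑4,4,5,5‑tetramethyl‑1,3,2‑dioxaborolane (7), CC(C)OB1OC(C)(C)C(C)(C)O1
Why: Proposed new method: LiN(iPr)2 removes a proton from the methyl group ortho to the ester (lateral lithiation, giving the vinylogous ester enolate 8), the benzylic carbon of 8 attacks the borate 7 to give the tetracoordinate, no longer acidic borate 9, and HCl expels isopropanol to release the benzylic boronic ester; the closest known reactions are the lateral lithiation–electrophile trapping of orsellinate esters and the deprotonation–borylation of benzylic and aryl C–H bonds with lithium amide/alkoxyborane pairs.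

Step 4
Reactants: 3 heptane‑1,7‑diyl bis(N,N‑diisopropylcarbamate); 10 ethyl 2,4‑bis(benzyloxy)‑6‑[(4,4,5,5‑tetramethyl‑1,3,2‑dioxaborolan‑2‑yl)methyl]benzoate; 11 4,4,5,5‑tetramethyl‑2‑pentyl‑1,3,2‑dioxaborolane
Product: 16 (3R)‑6,8‑bis(benzyloxy)‑3‑[(6S)‑6‑hydroxyundecyl]‑3,4‑dihydro‑1H‑isochromen‑1‑one, via dilithio bis‑carbamate 12 (not isolated), via bis‑borate 13 (not isolated), via bis(boronic ester) 14 (not isolated), via hydroxy ester 15 (not isolated)
Conditions: 3 (1.0 equiv), (−)‑sparteine (2.3 equiv), s‑BuLi (2.2 equiv), Et2O, −78 °C, 5 h; 11 (1.2 equiv), then 10 (0.8 equiv), −78 °C, 1 h; MgBr2·OEt2 (2.5 equiv), −78 °C → 35 °C, 16 h; then NaOH (2 M aq), H2O2 (30% aq), THF, 0 °C → rt; HCl (1 M aq) work‑up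
Reagents that add atoms: hydrogen peroxide, OO
Why: Proposed new method: s‑BuLi/(−)‑sparteine removes the pro‑S proton at each carbamate terminus to give the configurationally stable α‑lithiated carbamate 12 (an α‑oxygenated carbanion, so that a carbinol carbon reacts as the nucleophile), each C–Li bond adds to boron with retention and the borate 13 then undergoes 1,2‑migration of benzyl or pentyl from boron to carbon with inversion and loss of the carbamate, after which peroxide oxidation with retention gives 15 whose C2 alkoxide closes the lactone on the neighbouring ethyl ester; the spatial sense is the same at both ends and reads R at C3 but S at C6' only because the benzylic group outranks the chain whereas pentyl does not, and the closest known reaction is the Hoppe–Aggarwal lithiation–borylation of primary alkyl carbamates, run here at both ends of one chain with two different boronic esters, so the mixed product forms statistically (ceiling about 50 %) beside the two symmetrical ones.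

Step 5
Reactants: 16 (3R)‑6,8‑bis(benzyloxy)‑3‑[(6S)‑6‑hydroxyundecyl]‑3,4‑dihydro‑1H‑isochromen‑1‑one
Product: 17 (3R)‑6,8‑dihydroxy‑3‑[(6S)‑6‑hydroxyundecyl]‑3,4‑dihydro‑1H‑isochromen‑1‑one
Conditions: H2 (1 atm), Pd/C (10 wt%), EtOAc–EtOH, rt
Reagents that add atoms: none
Why: Catalytic hydrogenolysis cleaves both aryl benzyl ethers while the lactone, the secondary alcohol and both stereocentres are untouched.

**Compound list**
1 | heptane‑1,7‑diol | OCCCCCCCO | starting material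
2 | N,N‑diisopropylcarbamoyl chloride | CC(C)N(C(C)C)C(Cl)=O | starting material
3 | heptane‑1,7‑diyl bis(N,N‑diisopropylcarbamate) | CC(C)N(C(C)C)C(=O)OCCCCCCCOC(=O)N(C(C)C)C(C)C | intermediate
4 | ethyl 2,4‑dihydroxy‑6‑methylbenzoate (ethyl orsellinate) | CCOC(=O)c1c(C)cc(O)cc1O | starting material
5 | benzyl bromide | BrCc1ccccc1 | starting material
6 | ethyl 2,4‑bis(benzyloxy)‑6‑methylbenzoate | CCOC(=O)c1c(C)cc(OCc2ccccc2)cc1OCc1ccccc1 | intermediate
7 | 2‑isopropoxy‑4,4,5,5‑tetramethyl‑1,3,2‑dioxaborolane | CC(C)OB1OC(C)(C)C(C)(C)O1 | starting material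
8 | ethyl 2,4‑bis(benzyloxy)‑6‑(lithiomethyl)benzoate (benzylic lithium) | [Li]Cc1cc(OCc2ccccc2)cc(OCc2ccccc2)c1C(=O)OCC | intermediate
9 | lithium {[3,5‑bis(benzyloxy)‑2‑(ethoxycarbonyl)phenyl]methyl}(isopropoxy)(pinacolato)borate | [Li+].CCOC(=O)c1c(C[B-]2(OC(C)C)OC(C)(C)C(C)(C)O2)cc(OCc2ccccc2)cc1OCc1ccccc1 | intermediate
10 | ethyl 2,4‑bis(benzyloxy)‑6‑[(4,4,5,5‑tetramethyl‑1,3,2‑dioxaborolan‑2‑yl)methyl]benzoate | CCOC(=O)c1c(CB2OC(C)(C)C(C)(C)O2)cc(OCc2ccccc2)cc1OCc1ccccc1 | intermediate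
11 | 4,4,5,5‑tetramethyl‑2‑pentyl‑1,3,2‑dioxaborolane | CCCCCB1OC(C)(C)C(C)(C)O1 | starting material
12 | (1S,7S)‑1,7‑dilithioheptane‑1,7‑diyl bis(N,N‑diisopropylcarbamate) as its bis[(−)‑sparteine] complex (ligand not drawn) | [Li][C@H](OC(=O)N(C(C)C)C(C)C)CCCCC[C@H]([Li])OC(=O)N(C(C)C)C(C)C | intermediate
13 | dilithium bis‑borate: (1S,7S)‑heptane‑1,7‑diyl bis(N,N‑diisopropylcarbamate) carrying a pentyl(pinacolato)borate at C1 and a {[3,5‑bis(benzyloxy)‑2‑(ethoxycarbonyl)phenyl]methyl}(pinacolato)borate at C7 | [Li+].[Li+].CCCCC[B-]1(OC(C)(C)C(C)(C)O1)[C@H](OC(=O)N(C(C)C)C(C)C)CCCCC[C@H]([B-]1(Cc2cc(OCc3ccccc3)cc(OCc3ccccc3)c2C(=O)OCC)OC(C)(C)C(C)(C)O1)OC(=O)N(C(C)C)C(C)C | intermediate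
14 | ethyl 2,4‑bis(benzyloxy)‑6‑[(2R,8S)‑2,8‑bis(4,4,5,5‑tetramethyl‑1,3,2‑dioxaborolan‑2‑yl)tridecyl]benzoate | CCCCC[C@H](B1OC(C)(C)C(C)(C)O1)CCCCC[C@@H](B1OC(C)(C)C(C)(C)O1)Cc1cc(OCc2ccccc2)cc(OCc2ccccc2)c1C(=O)OCC | intermediate
15 | ethyl 2,4‑bis(benzyloxy)‑6‑[(2R,8S)‑2,8‑dihydroxytridecyl]benzoate | CCCCC[C@H](O)CCCCC[C@@H](O)Cc1cc(OCc2ccccc2)cc(OCc2ccccc2)c1C(=O)OCC | intermediate
16 | (3R)‑6,8‑bis(benzyloxy)‑3‑[(6S)‑6‑hydroxyundecyl]‑3,4‑dihydro‑1H‑isochromen‑1‑one | CCCCC[C@H](O)CCCCC[C@@H]1Cc2cc(OCc3ccccc3)cc(OCc3ccccc3)c2C(=O)O1 | intermediate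
17 | (3R)‑6,8‑dihydroxy‑3‑[(6S)‑6‑hydroxyundecyl]‑3,4‑dihydro‑1H‑isochromen‑1‑one | CCCCC[C@H](O)CCCCC[C@@H]1Cc2cc(O)cc(O)c2C(=O)O1 | target

**Step count**
Total steps: 5. Longest linear sequence: 4 steps (4 → 6 → 10 → 16 → 17).

**Three steps most likely to fail, with fallbacks**

Step 4 (key step). The hetero‑coupling is statistical, so 16 cannot exceed about half of the material and must be separated from the bis‑lactone and the aliphatic diol. Double lithiation may be incomplete, and residual C–Li could attack the ester or deprotonate the benzylic position of 10; adding 11 first is meant to limit that. Each centre is set at roughly 97:3, so a few percent of remote diastereomers will travel with the product. The fallback makes the two carbinol centres one after the other with no statistical step; it sets out from 10 and comes back to the route at 17. Bought hex‑5‑en‑1‑ol is carbamoylated with 2 (Et3N, CH2Cl2, reflux) to hex‑5‑en‑1‑yl N,N‑diisopropylcarbamate F1. s‑BuLi/(−)‑sparteine (Et2O, −78 °C) gives (1S)‑1‑lithiohex‑5‑en‑1‑yl N,N‑diisopropylcarbamate F2, which adds to 10 to form the lithium borate F3. 1,2‑Migration (MgBr2·OEt2, Et2O, reflux) gives the secondary boronic ester F4, and NaOH/H2O2 gives the hydroxy ester F5, which closes to (3R)‑6,8‑bis(benzyloxy)‑3‑(pent‑4‑en‑1‑yl)‑3,4‑dihydro‑1H‑isochromen‑1‑one F6. Cross‑metathesis of F6 with bought (S)‑oct‑1‑en‑3‑ol (3 equiv; second‑generation Hoveyda–Grubbs catalyst RuCl2(H2IMes)(=CH‑C6H4‑2‑OiPr), CH2Cl2, 40 °C) gives (3R)‑6,8‑bis(benzyloxy)‑3‑[(4E,6S)‑6‑hydroxyundec‑4‑en‑1‑yl]‑3,4‑dihydro‑1H‑isochromen‑1‑one F7. Hydrogenation under the conditions of step 5 saturates the alkene and removes both benzyl groups to give 17.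

Step 3. The lateral anion 8 may self‑condense, be borylated on oxygen instead of carbon, or 10 may protodeboronate on work‑up. The fallback leaves the ester out of the boronic ester and brings in the lactone carbonyl after the key step; it sets out from 3 and comes back at 16. Bought 3,5‑bis(benzyloxy)benzyl bromide is borylated with bis(pinacolato)diboron (Pd(dba)2, P(C6H4‑4‑OMe)3, KOAc, toluene, 50 °C) to 2‑[3,5‑bis(benzyloxy)benzyl]‑4,4,5,5‑tetramethyl‑1,3,2‑dioxaborolane F8. Under the conditions of step 4, 12 (from 3) takes up 11 and F8 to give the dilithium bis‑borate F9, then the bis(boronic ester) F10 and, after oxidation, (2R,8S)‑1‑[3,5‑bis(benzyloxy)phenyl]tridecane‑2,8‑diol F11. NBS (1.0 equiv, MeCN, 0 °C) brominates the ring position ortho to the side chain and para to a benzyloxy group, giving (2R,8S)‑1‑[3,5‑bis(benzyloxy)‑2‑bromophenyl]tridecane‑2,8‑diol F12. Carbonylative lactonisation (Pd(OAc)2, Xantphos, CO 1 atm, Et3N, toluene, 90 °C) closes the six‑membered lactone onto the C2 hydroxyl and gives 16. This fallback also covers the case where the ester of 10 does not survive step 4.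

Step 2. The 2‑hydroxyl is hydrogen‑bonded to the ester and may resist alkylation, leaving the mono‑ether. The fallback makes the two ethers by two different reactions; it sets out from 4 and comes back at 6. 4 is benzylated only at the free 4‑hydroxyl (5, 1.05 equiv, K2CO3, acetone, reflux) to ethyl 4‑(benzyloxy)‑2‑hydroxy‑6‑methylbenzoate F13. The chelated phenol is then etherified under Mitsunobu conditions (benzyl alcohol, PPh3, diisopropyl azodicarboxylate, THF, 0 °C → rt) to give 6.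

**Further compounds**
F1 | step 4 | hex‑5‑en‑1‑yl N,N‑diisopropylcarbamate | C=CCCCCOC(=O)N(C(C)C)C(C)C
F2 | step 4 | (1S)‑1‑lithiohex‑5‑en‑1‑yl N,N‑diisopropylcarbamate as its (−)‑sparteine complex (ligand not drawn) | [Li][C@H](OC(=O)N(C(C)C)C(C)C)CCCC=C
F3 | step 4 | lithium {[3,5‑bis(benzyloxy)‑2‑(ethoxycarbonyl)phenyl]methyl}[(1S)‑1‑(diisopropylcarbamoyloxy)hex‑5‑en‑1‑yl](pinacolato)borate | [Li+].C=CCCC[C@H]([B-]1(Cc2cc(OCc3ccccc3)cc(OCc3ccccc3)c2C(=O)OCC)OC(C)(C)C(C)(C)O1)OC(=O)N(C(C)C)C(C)C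
F4 | step 4 | ethyl 2,4‑bis(benzyloxy)‑6‑[(2R)‑2‑(4,4,5,5‑tetramethyl‑1,3,2‑dioxaborolan‑2‑yl)hept‑6‑en‑1‑yl]benzoate | C=CCCC[C@@H](B1OC(C)(C)C(C)(C)O1)Cc1cc(OCc2ccccc2)cc(OCc2ccccc2)c1C(=O)OCC
F5 | step 4 | ethyl 2,4‑bis(benzyloxy)‑6‑[(2R)‑2‑hydroxyhept‑6‑en‑1‑yl]benzoate | C=CCCC[C@@H](O)Cc1cc(OCc2ccccc2)cc(OCc2ccccc2)c1C(=O)OCC
F6 | step 4 | (3R)‑6,8‑bis(benzyloxy)‑3‑(pent‑4‑en‑1‑yl)‑3,4‑dihydro‑1H‑isochromen‑1‑one | C=CCCC[C@@H]1Cc2cc(OCc3ccccc3)cc(OCc3ccccc3)c2C(=O)O1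
F7 | step 4 | (3R)‑6,8‑bis(benzyloxy)‑3‑[(4E,6S)‑6‑hydroxyundec‑4‑en‑1‑yl]‑3,4‑dihydro‑1H‑isochromen‑1‑one | CCCCC[C@H](O)/C=C/CCC[C@@H]1Cc2cc(OCc3ccccc3)cc(OCc3ccccc3)c2C(=O)O1
F8 | step 3 | 2‑[3,5‑bis(benzyloxy)benzyl]‑4,4,5,5‑tetramethyl‑1,3,2‑dioxaborolane | CC1(C)OB(Cc2cc(OCc3ccccc3)cc(OCc3ccccc3)c2)OC1(C)C
F9 | step 3 | dilithium bis‑borate: (1S,7S)‑heptane‑1,7‑diyl bis(N,N‑diisopropylcarbamate) carrying a pentyl(pinacolato)borate at C1 and a [3,5‑bis(benzyloxy)benzyl](pinacolato)borate at C7 | [Li+].[Li+].CCCCC[B-]1(OC(C)(C)C(C)(C)O1)[C@H](OC(=O)N(C(C)C)C(C)C)CCCCC[C@H]([B-]1(Cc2cc(OCc3ccccc3)cc(OCc3ccccc3)c2)OC(C)(C)C(C)(C)O1)OC(=O)N(C(C)C)C(C)C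
F10 | step 3 | (2R,8S)‑1‑[3,5‑bis(benzyloxy)phenyl]‑2,8‑bis(4,4,5,5‑tetramethyl‑1,3,2‑dioxaborolan‑2‑yl)tridecane | CCCCC[C@H](B1OC(C)(C)C(C)(C)O1)CCCCC[C@@H](B1OC(C)(C)C(C)(C)O1)Cc1cc(OCc2ccccc2)cc(OCc2ccccc2)c1
F11 | step 3 | (2R,8S)‑1‑[3,5‑bis(benzyloxy)phenyl]tridecane‑2,8‑diol | CCCCC[C@H](O)CCCCC[C@@H](O)Cc1cc(OCc2ccccc2)cc(OCc2ccccc2)c1
F12 | step 3 | (2R,8S)‑1‑[3,5‑bis(benzyloxy)‑2‑bromophenyl]tridecane‑2,8‑diol | CCCCC[C@H](O)CCCCC[C@@H](O)Cc1cc(OCc2ccccc2)cc(OCc2ccccc2)c1Br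
F13 | step 2 | ethyl 4‑(benzyloxy)‑2‑hydroxy‑6‑methylbenzoate | CCOC(=O)c1c(C)cc(OCc2ccccc2)cc1O
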